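**Retrosynthetic overview**

- The target diol comes from the trans dimethyl 1-aryl-1,2-dihydronaphthalene-2,3-dicarboxylate by i-Bu2AlH reduction. That diester comes from the 1-aryltetralin-2,3-diester by C3 selenenylation and selenoxide elimination toward C4.
- Key disconnection: the C2–C3 bond of ring B. C2 and C3 each carry a carboxyl-level carbon (the later CH2OH groups), so both are ester α-carbons of the same nucleophilic polarity. The bond is made by oxidizing the dilithium bis-enolate of an open-chain diester with CuCl2.
- The open-chain diester comes from a ring-A cinnamate by Rh/(S)-BINAP 1,4-addition of 3,4-dimethoxyphenylboronic acid, which sets C1. The cinnamate comes from a Heck reaction of methyl acrylate with methyl 3-(2-iodo-3,4,5-trimethoxyphenyl)propanoate, made from 3-(3,4,5-trimethoxyphenyl)propanoic acid.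
- Ring order: ring A (trimethoxybenzene) and ring C (3,4-dimethoxyphenyl) are bought. Ring B is the only ring made, and it is closed in the key step.

Key step: step 5

Remark: locants are those of the naphthalene core (C1 diaryl methine, C2 and C3 the carbons bearing the carboxyl-level carbons, C4 the benzylic carbon on ring A, C8 the methoxy-bearing carbon next to C8a). With the CIP order trimethoxyaryl > dimethoxyphenyl > CH2, the C1 centre is (R) from the open-chain diester through to the target.

**Route**

Step 1
Reactants: 1 3-(3,4,5-trimethoxyphenyl)propanoic acid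
Product: 2 methyl 3-(3,4,5-trimethoxyphenyl)propanoate
Conditions: MeOH, H2SO4 (cat.), reflux
Reagents that add atoms: methanol, CO
Why: Fischer esterification, driven to completion by methanol as solvent, with the aryl methyl ethers inert to the acid.

Step 2
Reactants: 2 methyl 3-(3,4,5-trimethoxyphenyl)propanoate
Product: 3 methyl 3-(2-iodo-3,4,5-trimethoxyphenyl)propanoate
Conditions: N-iodosuccinimide (1.05 equiv), CF3CO2H (0.3 equiv), MeCN, rt, dark
Reagents that add atoms: N-iodosuccinimide, O=C1CCC(=O)N1I
Why: Electrophilic aromatic iodination with acid-activated N-iodosuccinimide should occur once at one of the two equivalent free ring positions, each ortho and para to a methoxy group, because the first iodine crowds and deactivates the ring toward a second substitution.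

Step 3
Reactants: 3 methyl 3-(2-iodo-3,4,5-trimethoxyphenyl)propanoate; 4 methyl acrylate
Product: 5 methyl (E)-3-[2,3,4-trimethoxy-6-(3-methoxy-3-oxopropyl)phenyl]prop-2-enoate
Conditions: Pd(OAc)2 (5 mol %), n-Bu4NCl (1 equiv), NaHCO3 (2.5 equiv), 4 (3 equiv), DMF, 90 °C
Reagents that add atoms: none
Why: Mizoroki–Heck reaction under ligand-free phase-transfer conditions, which suit hindered electron-rich aryl iodides, in which syn-insertion and syn-β-hydride elimination give the (E)-enoate while the saturated ester stays a spectator.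

Step 4
Reactants: 5 methyl (E)-3-[2,3,4-trimethoxy-6-(3-methoxy-3-oxopropyl)phenyl]prop-2-enoate; 6 3,4-dimethoxyphenylboronic acid
Product: 7 methyl (3R)-3-(3,4-dimethoxyphenyl)-3-[2,3,4-trimethoxy-6-(3-methoxy-3-oxopropyl)phenyl]propanoate
Conditions: Rh(acac)(C2H4)2 (5 mol %), (S)-BINAP (6 mol %), 6 (4 equiv, in portions), dioxane/H2O 10:1, 100 °C
Reagents that add atoms: none
Why: Hayashi–Miyaura asymmetric 1,4-addition, in which the aryl–rhodium complex of (S)-BINAP should insert the (E)-enoate on its α-si face and so deliver the aryl group to the face of the β-carbon that makes C1 (R), after which water protonates the rhodium enolate; the heat and the excess of 6 answer the hindrance of the twisted 2,6-disubstituted ring and protodeboronation.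

Step 5
Reactants: 7 methyl (3R)-3-(3,4-dimethoxyphenyl)-3-[2,3,4-trimethoxy-6-(3-methoxy-3-oxopropyl)phenyl]propanoate
Product: 9 dimethyl (1R,2S,3S)-1-(3,4-dimethoxyphenyl)-6,7,8-trimethoxy-1,2,3,4-tetrahydronaphthalene-2,3-dicarboxylate, via dilithium bis-enolate 8 (not isolated)
Conditions: 7 added slowly to LiN(i-Pr)2 (2.4 equiv), THF, −78 °C, 0.01 M; then CuCl2 (2.5 equiv, anhydrous, in DMF), −78 → 0 °C
Reagents that add atoms: none
Why: Slow addition of 7 to excess LiN(i-Pr)2 removes one α-hydrogen from each ester to give bis-enolate 8 (the doubly benzylic C1–H and the C4 hydrogens are far less acidic), divalent copper oxidizes one enolate by one electron to an α-ester radical that adds to the other enolate carbon, and a second CuCl2 oxidizes the resulting radical anion to the diester. The closest known reaction type is the intramolecular oxidative coupling of diester dienolates by divalent copper salts to cycloalkane-1,2-dicarboxylates. Ring B (C1, C2, C3, C4, C4a, C8a) closes in a 6-exo-trig mode, the radical carbon attacking an enolate C=C that lies outside the forming ring. C2 is controlled by C1: the C1 aryl group should sit pseudoaxial to avoid the C8 methoxy group and C2 should be attacked so that its ester ends anti to that aryl group, while C3 should follow a chair-like closure with its ester trans to the C2 ester, and because C3 is erased in step 6 its epimer serves equally. The step needs ring closure over coupling between molecules and over Claisen-type condensation, which is secured by the two arms being held on adjacent carbons of ring A (six-membered closure against a seven-membered Dieckmann ring), by high dilution and by complete double enolization before the oxidant arrives. Should some cis C1/C2 isomer form, it can be corrected at diester 13, where the C2 hydrogen is α to an ester and allylic and NaOMe in MeOH should equilibrate it to the trans arrangement.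

Step 6
Reactants: 9 dimethyl (1R,2S,3S)-1-(3,4-dimethoxyphenyl)-6,7,8-trimethoxy-1,2,3,4-tetrahydronaphthalene-2,3-dicarboxylate
Product: 11 dimethyl (1R,2R,3R)-1-(3,4-dimethoxyphenyl)-6,7,8-trimethoxy-3-(phenylselanyl)-1,2,3,4-tetrahydronaphthalene-2,3-dicarboxylate, via lithium C3 ester enolate 10 (not isolated)
Conditions: 9 added to LiN(i-Pr)2 (1.05 equiv), THF, −78 °C; then PhSeBr (1.2 equiv), THF, −78 °C
Reagents that add atoms: phenylselenyl bromide, Br[Se]c1ccccc1
Why: Ester enolate selenenylation: one equivalent of base should remove the C3 hydrogen, which is less hindered than the C2 hydrogen next to the diaryl-substituted C1 and gives the less strained enolate, and PhSeBr should then enter C3 anti to the pseudoaxial C1 aryl group, which places selenium cis to the C2 ester and trans to the C2 hydrogen.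

Step 7
Reactants: 11 dimethyl (1R,2R,3R)-1-(3,4-dimethoxyphenyl)-6,7,8-trimethoxy-3-(phenylselanyl)-1,2,3,4-tetrahydronaphthalene-2,3-dicarboxylate
Product: 13 dimethyl (1R,2S)-1-(3,4-dimethoxyphenyl)-6,7,8-trimethoxy-1,2-dihydronaphthalene-2,3-dicarboxylate, via selenoxide 12 (not isolated)
Conditions: H2O2 (30 % aq., 3 equiv), pyridine (2 equiv), CH2Cl2, 0 °C → rt
Reagents that add atoms: none
Why: Oxidation to the selenoxide followed by spontaneous syn-elimination, which should run toward C4 because selenium has a syn hydrogen only there (the C2 hydrogen is trans to it) and because this gives the alkene conjugated with ring A and the C3 ester, while pyridine buffers the benzeneselenenic acid and C1 and C2 are untouched.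

Step 8
Reactants: 13 dimethyl (1R,2S)-1-(3,4-dimethoxyphenyl)-6,7,8-trimethoxy-1,2-dihydronaphthalene-2,3-dicarboxylate
Product: 14 [(1R,2S)-1-(3,4-dimethoxyphenyl)-3-(hydroxymethyl)-6,7,8-trimethoxy-1,2-dihydronaphthalen-2-yl]methanol
Conditions: i-Bu2AlH (6 equiv), CH2Cl2, −78 → 0 °C; aq. potassium sodium tartrate work-up
Reagents that add atoms: none
Why: Hydride reduction with i-Bu2AlH, which should take the saturated ester to the primary alcohol and the conjugated ester by 1,2-addition to the allylic alcohol at low temperature without reducing the C3=C4 bond or epimerizing C1 and C2 under these non-basic conditions.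

**Compound list**

1 | 3-(3,4,5-trimethoxyphenyl)propanoic acid | COc1cc(CCC(=O)O)cc(OC)c1OC | starting material
2 | methyl 3-(3,4,5-trimethoxyphenyl)propanoate | COC(=O)CCc1cc(OC)c(OC)c(OC)c1 | intermediate
3 | methyl 3-(2-iodo-3,4,5-trimethoxyphenyl)propanoate | COC(=O)CCc1cc(OC)c(OC)c(OC)c1I | intermediate
4 | methyl acrylate | C=CC(=O)OC | starting material
5 | methyl (E)-3-[2,3,4-trimethoxy-6-(3-methoxy-3-oxopropyl)phenyl]prop-2-enoate | COC(=O)/C=C/c1c(CCC(=O)OC)cc(OC)c(OC)c1OC | intermediate
6 | 3,4-dimethoxyphenylboronic acid | COc1ccc(B(O)O)cc1OC | starting material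
7 | methyl (3R)-3-(3,4-dimethoxyphenyl)-3-[2,3,4-trimethoxy-6-(3-methoxy-3-oxopropyl)phenyl]propanoate | COc1ccc([C@@H](CC(=O)OC)c2c(CCC(=O)OC)cc(OC)c(OC)c2OC)cc1OC | intermediate
8 | dilithium bis-enolate of 7 (both ester α-carbons, C2 and C3, deprotonated; C1 R) | COc1ccc([C@@H](C=C(OC)O[Li])c2c(CC=C(OC)O[Li])cc(OC)c(OC)c2OC)cc1OC | intermediate
9 | dimethyl (1R,2S,3S)-1-(3,4-dimethoxyphenyl)-6,7,8-trimethoxy-1,2,3,4-tetrahydronaphthalene-2,3-dicarboxylate | COc1ccc([C@@H]2c3c(cc(OC)c(OC)c3OC)C[C@H](C(=O)OC)[C@H]2C(=O)OC)cc1OC | intermediate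
10 | lithium enolate of the C3 ester of 9 (C1 R, C2 S) | COc1ccc([C@@H]2c3c(cc(OC)c(OC)c3OC)CC(=C(OC)O[Li])[C@H]2C(=O)OC)cc1OC | intermediate
11 | dimethyl (1R,2R,3R)-1-(3,4-dimethoxyphenyl)-6,7,8-trimethoxy-3-(phenylselanyl)-1,2,3,4-tetrahydronaphthalene-2,3-dicarboxylate | COc1ccc([C@@H]2c3c(cc(OC)c(OC)c3OC)C[C@]([Se]c4ccccc4)(C(=O)OC)[C@H]2C(=O)OC)cc1OC | intermediate
12 | selenoxide of 11 (configuration at selenium not defined) | COc1ccc([C@@H]2c3c(cc(OC)c(OC)c3OC)C[C@]([Se](=O)c4ccccc4)(C(=O)OC)[C@H]2C(=O)OC)cc1OC | intermediate
13 | dimethyl (1R,2S)-1-(3,4-dimethoxyphenyl)-6,7,8-trimethoxy-1,2-dihydronaphthalene-2,3-dicarboxylate | COc1ccc([C@@H]2c3c(cc(OC)c(OC)c3OC)C=C(C(=O)OC)[C@H]2C(=O)OC)cc1OC | intermediate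
14 | [(1R,2S)-1-(3,4-dimethoxyphenyl)-3-(hydroxymethyl)-6,7,8-trimethoxy-1,2-dihydronaphthalen-2-yl]methanol (CNP0274357.1) | COc1ccc([C@@H]2c3c(cc(OC)c(OC)c3OC)C=C(CO)[C@H]2CO)cc1OC | target

**Step count**

Total step count: 8. Longest linear sequence: 8 steps (1 → 14); 4 and 6 are bought and enter in steps 3 and 4.

**Steps most likely to fail**

Step 5 (key step). What may go wrong:
- coupling between two molecules instead of within one;
- Claisen-type condensation of a half-enolized diester before the second deprotonation is complete;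
- C-chlorination of an enolate by CuCl2 in place of electron transfer;
- closure with the C2 ester cis to the C1 aryl group.

Fallback: from 7, the bis-enolate is trapped with Me3SiCl (LiN(i-Pr)2, Me3SiCl, THF, −78 °C) as the bis(trimethylsilyl ketene acetal) F1, which is isolated by non-aqueous work-up. It is then oxidized with TiCl4 in CH2Cl2 at −78 °C under high dilution. This is the known oxidative coupling of ketene silyl acetals to succinates through titanium enolates, applied within one molecule, and it comes back to the route at 9.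

Step 4. What may go wrong:
- insertion at the β-carbon, shielded on both faces by the ortho methoxy and ortho alkyl groups of the twisted ring, is slower than protodeboronation of the boronic acid;
- insertion proceeds with poor face selectivity.

Fallback: from 3, Heck coupling with acrylic acid under the palladium conditions of step 3 gives the cinnamic acid F2. Its pivaloyl mixed anhydride acylates (S)-4-phenyloxazolidin-2-one (t-BuCOCl, Et3N, LiCl, THF) to the N-enoyl imide F3. The aryl cuprate from (3,4-dimethoxyphenyl)magnesium bromide and CuBr·SMe2 (THF, −40 °C, at which the methyl ester should be spared) adds to the magnesium-chelated s-cis imide on the face away from the 4-phenyl group. This gives the conjugate adduct F4 with C1 (R). NaOMe in MeOH at 0 °C releases the auxiliary and comes back to the route at 7.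

Step 6. What may go wrong:
- deprotonation at C2 as well as C3, so that selenium is delivered in part to C2 and the later elimination destroys the C1 or C2 centre;
- delivery of selenium to the C3 face cis to the C2 hydrogen, which opens elimination toward C2.

Fallback: the two carboxyl groups are made different. From 3, Heck coupling with benzyl acrylate gives the benzyl cinnamate F5. The conditions of step 4 give the benzyl methyl diester F6, and those of step 5 give the benzyl methyl tetralin diester F7. H2 over palladium on carbon (EtOAc, rt) frees the C2 carboxylic acid F8. LiN(i-Pr)2 (2.1 equiv, THF, −78 °C) then removes the carboxyl proton and only the C3 hydrogen next to the methyl ester, since a carboxylate α-hydrogen is far less acidic. PhSeBr gives the C3 selenide acid F9, and Me3SiCHN2 (MeOH/toluene) methylates the acid and comes back to the route at 11.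

**Further compounds**

F1 | step 5 | bis(trimethylsilyl ketene acetal) of 7 (C1 R) | COc1ccc([C@@H](C=C(OC)O[Si](C)(C)C)c2c(CC=C(OC)O[Si](C)(C)C)cc(OC)c(OC)c2OC)cc1OC
F2 | step 4 | (E)-3-[2,3,4-trimethoxy-6-(3-methoxy-3-oxopropyl)phenyl]prop-2-enoic acid | OC(=O)/C=C/c1c(CCC(=O)OC)cc(OC)c(OC)c1OC
F3 | step 4 | methyl 3-[3,4,5-trimethoxy-2-[(E)-3-oxo-3-[(4S)-2-oxo-4-phenyl-1,3-oxazolidin-3-yl]prop-1-enyl]phenyl]propanoate | COC(=O)CCc1cc(OC)c(OC)c(OC)c1/C=C/C(=O)N2[C@@H](c3ccccc3)COC2=O
F4 | step 4 | methyl 3-[2-[(1R)-1-(3,4-dimethoxyphenyl)-3-oxo-3-[(4S)-2-oxo-4-phenyl-1,3-oxazolidin-3-yl]propyl]-3,4,5-trimethoxyphenyl]propanoate | COc1ccc([C@@H](CC(=O)N4[C@@H](c5ccccc5)COC4=O)c2c(CCC(=O)OC)cc(OC)c(OC)c2OC)cc1OC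
F5 | step 6 | benzyl (E)-3-[2,3,4-trimethoxy-6-(3-methoxy-3-oxopropyl)phenyl]prop-2-enoate | COC(=O)CCc1cc(OC)c(OC)c(OC)c1/C=C/C(=O)OCc2ccccc2
F6 | step 6 | benzyl (3R)-3-(3,4-dimethoxyphenyl)-3-[2,3,4-trimethoxy-6-(3-methoxy-3-oxopropyl)phenyl]propanoate | COc1ccc([C@@H](CC(=O)OCc3ccccc3)c2c(CCC(=O)OC)cc(OC)c(OC)c2OC)cc1OC
F7 | step 6 | 2-benzyl 3-methyl (1R,2S,3S)-1-(3,4-dimethoxyphenyl)-6,7,8-trimethoxy-1,2,3,4-tetrahydronaphthalene-2,3-dicarboxylate | COc1ccc([C@@H]2c3c(cc(OC)c(OC)c3OC)C[C@H](C(=O)OC)[C@H]2C(=O)OCc4ccccc4)cc1OC
F8 | step 6 | (1R,2S,3S)-1-(3,4-dimethoxyphenyl)-6,7,8-trimethoxy-3-(methoxycarbonyl)-1,2,3,4-tetrahydronaphthalene-2-carboxylic acid | COc1ccc([C@@H]2c3c(cc(OC)c(OC)c3OC)C[C@H](C(=O)OC)[C@H]2C(=O)O)cc1OC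
F9 | step 6 | (1R,2R,3R)-1-(3,4-dimethoxyphenyl)-6,7,8-trimethoxy-3-(methoxycarbonyl)-3-(phenylselanyl)-1,2,3,4-tetrahydronaphthalene-2-carboxylic acid | COc1ccc([C@@H]2c3c(cc(OC)c(OC)c3OC)C[C@]([Se]c4ccccc4)(C(=O)OC)[C@H]2C(=O)O)cc1OC
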